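## Structural features

Lespeflorin A3 is a (2S)-flavanone: aromatic ring A is fused to the dihydropyranone ring C (O1, C2, C3, C4=O, C4a, C8a), and C2 carries, through the single bond C2–C1′, a 2,2-dimethyl-2H-chromen-6-yl unit made of aromatic ring B and the dimethylpyran ring D. Ring A is pentasubstituted (C4a acyl, C5 H, C6 prenyl, C7 OH, C8 prenyl, C8a O1), so the free phenol O7 is flanked by both prenyl groups and C8 lies between the two ring oxygens. C2 is the only stereocentre; it has no stereogenic neighbour, but it is benzylic, bonded to O1 and β to the C4 carbonyl. This makes it labile: base opens ring C by E1cB (C3 enolate, loss of O1) to the 2′-hydroxychalcone, and acid can ionise C2–O1 because the ring D oxygen sits para to C1′; both paths racemise. The two trisubstituted prenyl alkenes (acid-induced cyclisation onto O7, oxidants, hydrogenation), the electron-rich styrenic alkene of ring D and the free phenol restrict what can be done late. The real difficulty is therefore double: to create C2 as one enantiomer in a bond-forming event that is not the reverse of its own racemisation, and to put two prenyl groups on C6 and C8 specifically, without O-prenylation or over-alkylation. The key step exploits that C2 is the β-carbon of the C4 carbonyl inside ring C and that its only exocyclic carbon substituent is the aryl carbon C1′, which is easily made as an aryl nucleophile: the stereocentre can be made by forming C2–C1′ on a flat, achiral chromone, while C6 and C8, the two positions ortho to O7, travel through that step as C–I bonds.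

## Logic of the disconnections

In one sentence: the ring B aryl group of 8 is added, under control of a chiral divalent-palladium catalyst, to C2 of the achiral, preformed ring A/ring C acceptor 12. Ring C is never closed at C2 and the O1–C2 bond is never made or broken.

17 ⇒ 16. The O7–Si bond is cut. The phenol must stay masked through steps 5 and 6, where it would bind palladium, deactivate the acceptor as a phenoxide and protonate the allylstannane. Nothing is gained in skeleton, but the free phenol between two prenyl groups appears only when no metal is left. The demand on the forward step is a cleavage that never generates the C3 enolate.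

16 ⇒ 13 + 14. The two aryl–CH2 bonds C6–C1″ and C8–C1‴ of the prenyl groups are cut. C6 and C8 are the two positions ortho to O7, exactly where electrophilic halogenation goes, so the ring carbons can act as electrophiles and the prenyl groups as nucleophiles. This is the reverse of the polarity of phenol C-prenylation and excludes O-prenylation and positional ambiguity. Ten carbons and both trisubstituted alkenes are removed, and the key step then runs on a substrate with no alkene on ring A. The forward step must couple twice at hindered C–I bonds, transfer the allyl unit at its unsubstituted terminus, and be neutral enough to leave C2 untouched.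

13 ⇒ 12 + 8 (key disconnection). The C2–C1′ bond is cut. The stereocentre is then formed in an irreversible C–C bond formation on a planar ring C whose O1–C2 bond already exists, so the oxa-Michael equilibrium that racemises flavanones is bypassed. The chiral target skeleton falls into two flat, achiral partners of similar size. The forward step must discriminate the two faces of C2 by the catalyst alone, must involve no zerovalent palladium (two C–I bonds), and must engage the enone faster than the ring D alkene of 8.

12 ⇒ 11 ⇒ 9. The O7–Si bond and then the C6–I and C8–I bonds are cut. O7 activates only its two ortho positions, so both halogens are placed in one operation on a commercial heterocycle. The demand is that iodination stays on ring A and spares C3 of the pyranone.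

8 ⇒ 5. The aryl C–B bond is cut, leading back to the bromide. The metalation must be compatible with the ring D alkene.

5 ⇒ 1 + 2. The O–CMe2 bond and the aryl–CH= bond of ring D are cut, reducing the bicycle to two commodity chemicals. The forward step must form the C–C bond ortho to the phenol oxygen and then close the pyran.

## Other disconnections considered

Alternative 1: (the first that comes to mind) Cut O1–C2 and then the Cα–Cβ bond of the resulting enone. Forward: Claisen–Schmidt condensation of ketone A1 (1-[2,4-dihydroxy-3,5-bis(3-methylbut-2-en-1-yl)phenyl]ethan-1-one) with aldehyde A2 (2,2-dimethyl-2H-chromene-6-carbaldehyde) to the 2′-hydroxychalcone A3, then catalytic asymmetric 6-endo oxa-Michael closure. Grounds for preferring the chosen plan: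
- The stereo-defining O1–C2 bond would be formed in a reversible step whose reverse is the racemisation pathway, so the enantiomeric purity is bounded by equilibration.
- The acceptor in A3 is deactivated twice: the ring D oxygen donates into Cβ, and the para hydroxyl (the later O7) donates into the carbonyl. An unactivated chalcone of this kind asks the most of a bifunctional catalyst.
- A1 needs a twofold C-prenylation of a resorcinol ketone in competition with O-alkylation and over-alkylation.

The chosen plan forms a C–C bond irreversibly on a rigid acceptor and introduces both prenyl groups at positions defined by C–I bonds.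

Alternative 2: Cut ring A itself (Danheiser benzannulation). Forward: thermolysis of 2-(3-methylbut-2-en-1-yl)cyclobut-2-en-1-one A4 with the siloxyalkyne A5 (tri(propan-2-yl)[(5-methylhex-4-en-1-yn-1-yl)oxy]silane). [2+2] cycloaddition of the derived vinylketene forms C8a–C8 and C6–C7, and 4π opening followed by 6π closure forms C4a–C8a. The product is phenol A6 (2,4-bis(3-methylbut-2-en-1-yl)-3-{[tri(propan-2-yl)silyl]oxy}phenol), with both prenyl groups, a free O1–H and a silylated O7 placed by the ring construction. Grounds for preferring the chosen plan:
- The regiochemistry is attractive, but the step leaves ring C and the only stereocentre untouched.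
- A6 would still need C-acylation at C4a in the presence of acid-sensitive prenyl groups, and then an enantioselective closure with the weaknesses of Alternative 1.
- A4 is a 2-substituted cyclobutenone with no short preparation.
- The ketene intermediates can be intercepted intramolecularly by the prenyl alkenes.
- The step count would be roughly double.

Because C6 and C8 are both ortho to O7, the same substitution pattern is reached in the chosen plan by one iodination and one coupling step.

Alternative 3: Cut C3–C4 with reversed polarity at C4, then O1–C2. Forward: a metalated 1,3-dithiane acyl-anion equivalent of a ring A salicylaldehyde opens the CH2 terminus of epoxide A7 ((2S)-2-(2,2-dimethyl-2H-chromen-6-yl)oxirane). This gives hydroxy dithiane A8 ((1R)-1-(2,2-dimethyl-2H-chromen-6-yl)-2-{2-[2-hydroxy-3,5-bis(3-methylbut-2-en-1-yl)-4-{[tri(propan-2-yl)silyl]oxy}phenyl]-1,3-dithian-2-yl}ethan-1-ol). Mitsunobu closure with inversion then forms O1–C2, and the dithioacetal is hydrolysed. Grounds for preferring the chosen plan: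
- The closure is an SN2 displacement at a benzylic carbon that is para to the ring D oxygen, so ionisation competes and stereochemical fidelity is in doubt.
- Unmasking the dithioacetal needs thiophilic metal salts or oxidants that also attack the prenyl and chromene alkenes.
- The sequence is longer and still needs a prenylated ring A aldehyde.

Key step: step 5

Assumption: flavanone numbering is used throughout (ring B atoms primed). The facial preference of the pyridine-oxazoline palladium catalyst on 12 is assigned by analogy with cyclic enones. Compounds 9 and 14 and both ligand antipodes are taken as commercial.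

## Steps

Step 1
Reactants: 1 4-bromophenol; 2 3-methylbut-2-enal
Product: 5 6-bromo-2,2-dimethyl-2H-chromene, via benzodioxaborinine 3 (not isolated), via ortho-quinone methide 4 (not isolated)
Conditions: PhB(OH)2 (1.1 equiv), AcOH (cat.), toluene, reflux, Dean–Stark
Reagents that add atoms: none
Why: Phenylboronic acid-templated ortho-hydroxyalkylation of the phenol by the enal gives 3, which fragments thermally to 4; oxa-6π-electrocyclisation then closes ring D (chromene annulation of a phenol with an enal), and the bromine para to oxygen ends at C6 of the chromene.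

Step 2
Reactants: 5 6-bromo-2,2-dimethyl-2H-chromene
Product: 8 (2,2-dimethyl-2H-chromen-6-yl)boronic acid, via aryllithium 6 (not isolated), via lithium aryltriisopropoxyborate 7 (not isolated)
Conditions: n-BuLi, THF, −78 °C; B(OiPr)3, −78 °C to rt; 1 M HCl (aq), 0 °C
Reagents that add atoms: triisopropyl borate, CC(C)OB(OC(C)C)OC(C)C; water, O
Why: Bromine–lithium exchange at −78 °C is faster than any addition to the styrenic alkene; trapping of 6 with the borate gives ate complex 7, which is hydrolysed on brief mild acidic work-up (lithiation–borylation).

Step 3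
Reactants: 9 7-hydroxy-4H-chromen-4-one
Product: 11 7-hydroxy-6,8-diiodo-4H-chromen-4-one, via 8-iodochromone 10 (not isolated)
Conditions: N-iodosuccinimide (2.1 equiv), TsOH·H2O (10 mol %), MeCN, rt, dark
Reagents that add atoms: N-iodosuccinimide, O=C1CCC(=O)N1I
Why: Electrophilic aromatic iodination: O7 activates only its ortho positions C8 (also ortho to O1, expected first) and C6 (para to O1), whereas C5 is meta to both oxygens and C3 of the electron-poor pyranone is far less nucleophilic, so two equivalents of iodonium should be consumed on ring A.

Step 4
Reactants: 11 7-hydroxy-6,8-diiodo-4H-chromen-4-one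
Product: 12 6,8-diiodo-7-{[tri(propan-2-yl)silyl]oxy}-4H-chromen-4-one
Conditions: i-Pr3SiCl, imidazole, DMF, 40 °C
Reagents that add atoms: chlorotri(propan-2-yl)silane, CC(C)[Si](Cl)(C(C)C)C(C)C
Why: Standard silylation of an acidic phenol through the N-silylimidazolium species; the bulky silyl ether is chosen because it should survive steps 5 and 6, keeps the phenol from binding palladium, and is removable with buffered fluoride.

Step 5
Reactants: 12 6,8-diiodo-7-{[tri(propan-2-yl)silyl]oxy}-4H-chromen-4-one; 8 (2,2-dimethyl-2H-chromen-6-yl)boronic acid
Product: 13 (2S)-2-(2,2-dimethyl-2H-chromen-6-yl)-6,8-diiodo-7-{[tri(propan-2-yl)silyl]oxy}-2,3-dihydro-4H-chromen-4-one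
Conditions: Pd(OCOCF3)2 (10 mol %), (R)-4-tert-butyl-2-(pyridin-2-yl)-4,5-dihydrooxazole [(R)-t-BuPyOx] (12 mol %), NH4PF6 (30 mol %), H2O (5 equiv), 8 (2 equiv), ClCH2CH2Cl, 60 °C
Reagents that add atoms: none
Why: Transmetalation of 8 to the cationic, ligand-bound divalent palladium gives an arylpalladium species that binds the C2=C3 bond of 12 and inserts it (enantio-determining carbopalladation), placing the aryl group on C2 and palladium on C3; the palladium enolate is then protonated by water/NH4+ faster than it can undergo β-hydride elimination, which releases 13 and regenerates divalent palladium without any zerovalent stage. The closest known reaction type is the pyridine-oxazoline/Pd(OCOCF3)2-catalysed asymmetric conjugate addition of arylboronic acids to chromones, which gives flavanones directly. The step closes no ring: ring C is already present and only the exocyclic C2–C1′ bond is formed. The C2 configuration is controlled by the ligand: in the insertion transition state the tert-butyl group of the oxazoline clashes with the carbonyl-side flank of the acceptor (C4/C4a with its peri C5–H), so one face of the planar chromone is preferred; transposing the established model in which the (S)-ligand gives (R)-3-aryl-3-methylcyclohexanones (same face, with the priorities of aryl and ring heteroatom exchanged), the (R)-ligand is expected to give 2S, and the antipodal ligand is equally available should the sense prove opposite. Chemoselectivity over the two C–I bonds rests on the absence of zerovalent palladium, and over the ring D alkene of 8 on the faster insertion of the polarised enone. The silyl ether keeps the acidic O7–H from binding palladium or deactivating the acceptor as a phenoxide. The weakly acidic medium gives the C3 enolate no lifetime, so the retro-oxa-Michael pathway that racemises flavanones is not accessible.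

Step 6
Reactants: 13 (2S)-2-(2,2-dimethyl-2H-chromen-6-yl)-6,8-diiodo-7-{[tri(propan-2-yl)silyl]oxy}-2,3-dihydro-4H-chromen-4-one; 14 tributyl(3-methylbut-2-en-1-yl)stannane
Product: 16 (2S)-2-(2,2-dimethyl-2H-chromen-6-yl)-6,8-bis(3-methylbut-2-en-1-yl)-7-{[tri(propan-2-yl)silyl]oxy}-2,3-dihydro-4H-chromen-4-one, via monoprenyl iodide 15 (not isolated)
Conditions: Pd(PPh3)4 (10 mol %), 14 (3 equiv), toluene (degassed), 100 °C, dark
Reagents that add atoms: none
Why: Twofold Stille coupling: zerovalent palladium inserts into each C–I bond (the less hindered C6–I expected first), the allylic stannane transmetalates, and reductive elimination at the unsubstituted allyl terminus gives linear prenyl groups; the base-free, fluoride-free, neutral medium should leave the C2 configuration and the silyl ether intact.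

Step 7
Reactants: 16 (2S)-2-(2,2-dimethyl-2H-chromen-6-yl)-6,8-bis(3-methylbut-2-en-1-yl)-7-{[tri(propan-2-yl)silyl]oxy}-2,3-dihydro-4H-chromen-4-one
Product: 17 lespeflorin A3, (2S)-2-(2,2-dimethyl-2H-chromen-6-yl)-7-hydroxy-6,8-bis(3-methylbut-2-en-1-yl)-2,3-dihydro-4H-chromen-4-one
Conditions: Bu4NF (1.2 equiv), AcOH (1.5 equiv), THF, 0 °C to rt
Reagents that add atoms: none
Why: Fluoride-induced cleavage of the aryl silyl ether; acetic acid buffers the medium so that no C3 enolate forms and ring C cannot open by retro-oxa-Michael, and neither the prenyl nor the chromene alkenes react.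

## Compound list

1 | 4-bromophenol | Oc1ccc(Br)cc1 | starting material
2 | 3-methylbut-2-enal | CC(C)=CC=O | starting material
3 | 6-bromo-4-(2-methylprop-1-en-1-yl)-2-phenyl-4H-1,3,2-benzodioxaborinine (racemic) | CC(C)=CC1OB(c2ccccc2)Oc2ccc(Br)cc21 | intermediate (not isolated)
4 | 4-bromo-6-(3-methylbut-2-en-1-ylidene)cyclohexa-2,4-dien-1-one | CC(C)=CC=C1C=C(Br)C=CC1=O | intermediate (not isolated)
5 | 6-bromo-2,2-dimethyl-2H-chromene | CC1(C)C=Cc2cc(Br)ccc2O1 | intermediate
6 | (2,2-dimethyl-2H-chromen-6-yl)lithium | [Li]c1ccc2c(c1)C=CC(C)(C)O2 | intermediate (not isolated)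
7 | lithium (2,2-dimethyl-2H-chromen-6-yl)tri(propan-2-yloxy)borate | [Li+].CC(C)O[B-](OC(C)C)(OC(C)C)c1ccc2c(c1)C=CC(C)(C)O2 | intermediate (not isolated)
8 | (2,2-dimethyl-2H-chromen-6-yl)boronic acid | OB(O)c1ccc2c(c1)C=CC(C)(C)O2 | intermediate
9 | 7-hydroxy-4H-chromen-4-one | O=c1ccoc2cc(O)ccc12 | starting material
10 | 7-hydroxy-8-iodo-4H-chromen-4-one | O=c1ccoc2c(I)c(O)ccc12 | intermediate (not isolated)
11 | 7-hydroxy-6,8-diiodo-4H-chromen-4-one | O=c1ccoc2c(I)c(O)c(I)cc12 | intermediate
12 | 6,8-diiodo-7-{[tri(propan-2-yl)silyl]oxy}-4H-chromen-4-one | O=c1ccoc2c(I)c(O[Si](C(C)C)(C(C)C)C(C)C)c(I)cc12 | intermediate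
13 | (2S)-2-(2,2-dimethyl-2H-chromen-6-yl)-6,8-diiodo-7-{[tri(propan-2-yl)silyl]oxy}-2,3-dihydro-4H-chromen-4-one | Ic1cc2c(c(I)c1O[Si](C(C)C)(C(C)C)C(C)C)O[C@H](c1ccc3c(c1)C=CC(C)(C)O3)CC2=O | intermediate
14 | tributyl(3-methylbut-2-en-1-yl)stannane | CCCC[Sn](CCCC)(CCCC)CC=C(C)C | starting material
15 | (2S)-2-(2,2-dimethyl-2H-chromen-6-yl)-8-iodo-6-(3-methylbut-2-en-1-yl)-7-{[tri(propan-2-yl)silyl]oxy}-2,3-dihydro-4H-chromen-4-one | CC(C)=CCc1cc2c(c(I)c1O[Si](C(C)C)(C(C)C)C(C)C)O[C@H](c1ccc3c(c1)C=CC(C)(C)O3)CC2=O | intermediate (not isolated)
16 | (2S)-2-(2,2-dimethyl-2H-chromen-6-yl)-6,8-bis(3-methylbut-2-en-1-yl)-7-{[tri(propan-2-yl)silyl]oxy}-2,3-dihydro-4H-chromen-4-one | CC(C)=CCc1cc2c(c(CC=C(C)C)c1O[Si](C(C)C)(C(C)C)C(C)C)O[C@H](c1ccc3c(c1)C=CC(C)(C)O3)CC2=O | intermediate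
17 | lespeflorin A3, (2S)-2-(2,2-dimethyl-2H-chromen-6-yl)-7-hydroxy-6,8-bis(3-methylbut-2-en-1-yl)-2,3-dihydro-4H-chromen-4-one | CC(C)=CCc1cc2c(c(CC=C(C)C)c1O)O[C@H](c1ccc3c(c1)C=CC(C)(C)O3)CC2=O | target

## Step count and least certain steps

Total step count: 7.
Longest linear sequence: 5 steps (9 → 11 → 12 → 13 → 16 → 17, steps 3 to 7). The branch 1 → 5 → 8 (steps 1 and 2) joins at step 5 and is equally long.

**Step 5 (key step).**
- What may go wrong: carbopalladation may be slow, because the carbonyl of the acceptor is deactivated by the para silyloxy group. Protodeboronation of the electron-rich 8, or arylpalladium insertion into the ring D alkene of a second molecule of 8, would then consume the nucleophile. Facial discrimination by the ligand may be imperfect. Part of the silyl ether may be lost to fluoride released from NH4PF6, which would simply lead into the fallback given for step 7.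
- Fallback (sets out from 12 and 8, returns at 13): the two compounds would be joined without stereocontrol by the more reactive achiral catalyst Pd(OCOCF3)2/2,2′-bipyridine (aqueous ClCH2CH2Cl, 60 °C). This gives racemic 2-(2,2-dimethyl-2H-chromen-6-yl)-6,8-diiodo-7-{[tri(propan-2-yl)silyl]oxy}-2,3-dihydro-4H-chromen-4-one F1. The enantiomers would then be separated by kinetic resolution through asymmetric transfer hydrogenation (RuCl(p-cymene)[(R,R)-TsDPEN], HCO2H/Et3N 5:2, EtOAc, rt, stopped just past half conversion). Hydride is delivered anti to the C2 aryl group, and the (2R)-ketone is expected to be reduced faster to the 2,4-cis alcohol (2R,4R)-2-(2,2-dimethyl-2H-chromen-6-yl)-6,8-diiodo-7-{[tri(propan-2-yl)silyl]oxy}-3,4-dihydro-2H-chromen-4-ol F2. F2 is removed by chromatography and the unreacted (2S)-ketone is 13. The antipodal ruthenium catalyst would be used if the matched pairing proved to be the opposite one.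

**Step 6.**
- What may go wrong: allyl transfer with transposition (coupling at the dimethyl-substituted terminus, giving 1,1-dimethylallyl groups); incomplete second coupling at the more hindered C8–I, flanked by O1 and the silyl ether; hydrodeiodination.
- Fallback (sets out from 13, returns at 16): twofold Stille coupling with allyltributylstannane (Pd(PPh3)4, toluene, 100 °C), for which the two allyl termini are identical, would give (2S)-2-(2,2-dimethyl-2H-chromen-6-yl)-6,8-di(prop-2-en-1-yl)-7-{[tri(propan-2-yl)silyl]oxy}-2,3-dihydro-4H-chromen-4-one F3. Twofold cross-metathesis of F3 with excess 2-methylbut-2-ene (second-generation Grubbs catalyst RuCl2(=CHPh)(H2IMes)(PCy3), CH2Cl2, 40 °C) would then convert both allyl groups into prenyl groups and give 16. The ring D alkene is cyclic, disubstituted and unstrained, and should not take part.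

**Step 7.**
- What may go wrong: opening of ring C by retro-oxa-Michael (E1cB through the C3 enolate) if the fluoride medium becomes basic, which would erode the C2 configuration; sluggish cleavage of a silyl ether buried between two prenyl groups.
- Fallback (sets out from 13, returns at 17): the order of the last two operations would be reversed. The silyl ether of 13, whose phenoxide is a far better leaving group, would be cleaved under acidic conditions (HF·pyridine, THF/pyridine, 0 °C) to (2S)-2-(2,2-dimethyl-2H-chromen-6-yl)-7-hydroxy-6,8-diiodo-2,3-dihydro-4H-chromen-4-one F4. F4 would then be coupled as the free phenol with excess 14 (Pd(PPh3)4, toluene, 100 °C) to give 17 directly, so that fluoride never meets the prenylated flavanone.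

**Step 1.**
- What may go wrong: low conversion, because the para bromine lowers the nucleophilicity of the ortho carbons; self-condensation of 2 under the acidic, hot conditions.
- Fallback (sets out from 1, returns at 5): O-alkylation of 1 with 3-chloro-3-methylbut-1-yne (K2CO3, KI, acetone, reflux) would give the aryl propargyl ether 1-bromo-4-[(2-methylbut-3-yn-2-yl)oxy]benzene F5. Heating F5 (N,N-diethylaniline, 190 °C) would bring about propargyl Claisen rearrangement, 1,5-hydrogen shift and oxa-6π-electrocyclisation to 5.

## Further compounds

F1 | step 5 | rac-2-(2,2-dimethyl-2H-chromen-6-yl)-6,8-diiodo-7-{[tri(propan-2-yl)silyl]oxy}-2,3-dihydro-4H-chromen-4-one | Ic1cc2c(c(I)c1O[Si](C(C)C)(C(C)C)C(C)C)OC(c1ccc3c(c1)C=CC(C)(C)O3)CC2=O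
F2 | step 5 | (2R,4R)-2-(2,2-dimethyl-2H-chromen-6-yl)-6,8-diiodo-7-{[tri(propan-2-yl)silyl]oxy}-3,4-dihydro-2H-chromen-4-ol | Ic1cc2c(c(I)c1O[Si](C(C)C)(C(C)C)C(C)C)O[C@@H](c1ccc3c(c1)C=CC(C)(C)O3)C[C@H]2O
F3 | step 6 | (2S)-2-(2,2-dimethyl-2H-chromen-6-yl)-6,8-di(prop-2-en-1-yl)-7-{[tri(propan-2-yl)silyl]oxy}-2,3-dihydro-4H-chromen-4-one | C=CCc1cc2c(c(CC=C)c1O[Si](C(C)C)(C(C)C)C(C)C)O[C@H](c1ccc3c(c1)C=CC(C)(C)O3)CC2=O
F4 | step 7 | (2S)-2-(2,2-dimethyl-2H-chromen-6-yl)-7-hydroxy-6,8-diiodo-2,3-dihydro-4H-chromen-4-one | Oc1c(I)cc2c(c1I)O[C@H](c1ccc3c(c1)C=CC(C)(C)O3)CC2=O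
F5 | step 1 | 1-bromo-4-[(2-methylbut-3-yn-2-yl)oxy]benzene | C#CC(C)(C)Oc1ccc(Br)cc1
A1 | alternative 1 | 1-[2,4-dihydroxy-3,5-bis(3-methylbut-2-en-1-yl)phenyl]ethan-1-one | CC(=O)c1cc(CC=C(C)C)c(O)c(CC=C(C)C)c1O
A2 | alternative 1 | 2,2-dimethyl-2H-chromene-6-carbaldehyde | CC1(C)C=Cc2cc(C=O)ccc2O1
A3 | alternative 1 | (E)-1-[2,4-dihydroxy-3,5-bis(3-methylbut-2-en-1-yl)phenyl]-3-(2,2-dimethyl-2H-chromen-6-yl)prop-2-en-1-one | CC(C)=CCc1cc(C(=O)/C=C/c2ccc3c(c2)C=CC(C)(C)O3)c(O)c(CC=C(C)C)c1O
A4 | alternative 2 | 2-(3-methylbut-2-en-1-yl)cyclobut-2-en-1-one | O=C1CC=C1CC=C(C)C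
A5 | alternative 2 | tri(propan-2-yl)[(5-methylhex-4-en-1-yn-1-yl)oxy]silane | CC(C)=CCC#CO[Si](C(C)C)(C(C)C)C(C)C
A6 | alternative 2 | 2,4-bis(3-methylbut-2-en-1-yl)-3-{[tri(propan-2-yl)silyl]oxy}phenol | CC(C)=CCc1ccc(O)c(CC=C(C)C)c1O[Si](C(C)C)(C(C)C)C(C)C
A7 | alternative 3 | (2S)-2-(2,2-dimethyl-2H-chromen-6-yl)oxirane | CC1(C)C=Cc2cc([C@H]3CO3)ccc2O1
A8 | alternative 3 | (1R)-1-(2,2-dimethyl-2H-chromen-6-yl)-2-{2-[2-hydroxy-3,5-bis(3-methylbut-2-en-1-yl)-4-{[tri(propan-2-yl)silyl]oxy}phenyl]-1,3-dithian-2-yl}ethan-1-ol | CC(C)=CCc1cc(C2(C[C@@H](O)c3ccc4c(c3)C=CC(C)(C)O4)SCCCS2)c(O)c(CC=C(C)C)c1O[Si](C(C)C)(C(C)C)C(C)C
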